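**Retrosynthetic overview**
- Key cut: the bond between the quaternary ring carbon and the side-chain ketone carbon. The acyl carbon is used as an acyl-nickel species (an acyl anion equivalent) and joined to a tertiary alkyl bromide, so two carbons that are both normally electrophilic are coupled.
- The tertiary bromide comes from radical Markovnikov hydrobromination of (R)-dihydro-α-ionone, itself from conjugate reduction of (R)-(+)-α-ionone, which supplies the ring CH stereocentre.
- The acyl donor comes from chemoselective oxidative cleavage of the distal alkene of geranyl acetate; the (E)-allylic acetate is carried through untouched.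
- No ring is formed: the cyclohexane is bought intact. The quaternary stereocentre is set in the coupling under control of the neighbouring CH stereocentre.

Assumption: the SMILES is read as the (1R,2R)-cyclohexane, antipodal to the sclareol/sclareolide series (which therefore cannot be used), and (R)-(+)-α-ionone of ≥98% ee (natural flavour grade) is taken as commercially available.

**Route**

Step 1
Reactants: 1 (R)-(+)-α-ionone
Product: 3 (R)-dihydro-α-ionone [4-[(1R)-2,6,6-trimethylcyclohex-2-en-1-yl]butan-2-one], via triethylsilyl enol ether 2 (not isolated)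
Conditions: Et3SiH (1.2 equiv), RhCl(PPh3)3 (0.5 mol %), toluene, 50 °C; then 1 M HCl, THF, 0 °C
Reagents that add atoms: none
Why: Rhodium-catalysed 1,4-hydrosilylation (conjugate reduction) touches only the enone C=C under neutral conditions, so the hindered ring alkene stays and the allylic ring stereocentre, which base would epimerise through the dienolate, is carried through as (R).

Step 2
Reactants: 3 (R)-dihydro-α-ionone
Product: 4 4-[(1R)-2-bromo-2,6,6-trimethylcyclohexyl]butan-2-one (both epimers at the C–Br carbon)
Conditions: Co(acac)2 (25 mol %), t-BuOOH (25 mol %), Et3SiH (3 equiv), TsBr (2.5 equiv), n-PrOH, 23 °C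
Reagents that add atoms: p-toluenesulfonyl bromide (TsBr), Cc1ccc(cc1)S(=O)(=O)Br
Why: Mukaiyama-type metal-hydride hydrogen-atom-transfer hydrobromination puts H on the less substituted alkene carbon and the tertiary radical takes Br from TsBr, so no carbocation forms that could cyclise onto the ketone oxygen or eliminate towards the ring CH stereocentre; the C–Br configuration is irrelevant because it becomes a planar radical in step 4.

Step 3
Reactants: 5 geranyl acetate
Product: 7 (4E)-6-acetoxy-4-methylhex-4-enoic acid, via aldehyde 6 (not isolated)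
Conditions: O3 (1.0 equiv, Sudan Red 7B end point), MeCN/H2O (9:1), 0 °C; N2 purge; then NaClO2 (2 equiv), NaH2PO4, 0 °C → rt
Reagents that add atoms: ozone, [O-][O+]=O; sodium chlorite, [Na+].[O-]Cl=O
Why: Chemoselective ozonolysis cleaves the electron-rich 6,7-alkene faster than the 2,3-alkene deactivated by the allylic acetate, water releasing the aldehyde from the carbonyl oxide, and a Pinnick oxidation in the same pot (the H2O2 formed in the first stage scavenging HOCl) gives the acid with the (E)-alkene unchanged.

Step 4
Reactants: 4 4-[(1R)-2-bromo-2,6,6-trimethylcyclohexyl]butan-2-one; 7 (4E)-6-acetoxy-4-methylhex-4-enoic acid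
Product: 9 CNP0326957.1 [(2E)-3-methyl-6-oxo-6-[(1R,2R)-1,3,3-trimethyl-2-(3-oxobutyl)cyclohexyl]hex-2-en-1-yl acetate], via mixed carbonic anhydride 8 (not isolated)
Conditions: 7 (1.5 equiv), Boc2O (1.6 equiv), MgCl2 (1.5 equiv), Ni(acac)2 (10 mol %), 4,4'-di-tert-butyl-2,2'-bipyridine (12 mol %), Zn dust (3 equiv), THF/MeCN (1:1), 25 °C
Reagents that add atoms: none
Why: In this nickel-catalysed reductive cross-electrophile acylation, zerovalent nickel inserts into anhydride 8 to give an acyl-nickel species that acts as an acyl anion equivalent, captures the tertiary radical released from 4 by bromine abstraction and reductively eliminates the α-quaternary ketone; the bulky acyl-nickel is expected to add to the planar radical anti to the neighbouring 3-oxobutyl chain (the usual trans preference of 2-substituted cyclohexyl radicals, with the syn-axial methyl of the gem-dimethyl group disfavouring axial attack), which gives the (1R) centre, and any minor epimer is removed by chromatography.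

**Compound list**
1 | (R)-(+)-α-ionone, (3E)-4-[(1R)-2,6,6-trimethylcyclohex-2-en-1-yl]but-3-en-2-one | CC(=O)/C=C/[C@H]1C(C)=CCCC1(C)C | starting material
2 | triethyl{[(2Z)-4-[(1R)-2,6,6-trimethylcyclohex-2-en-1-yl]but-2-en-2-yl]oxy}silane | C/C(O[Si](CC)(CC)CC)=C/C[C@H]1C(C)=CCCC1(C)C | intermediate
3 | (R)-dihydro-α-ionone, 4-[(1R)-2,6,6-trimethylcyclohex-2-en-1-yl]butan-2-one | CC(=O)CC[C@H]1C(C)=CCCC1(C)C | intermediate
4 | 4-[(1R)-2-bromo-2,6,6-trimethylcyclohexyl]butan-2-one (both epimers at the C–Br carbon) | CC(=O)CC[C@H]1C(C)(Br)CCCC1(C)C | intermediate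
5 | geranyl acetate, (2E)-3,7-dimethylocta-2,6-dien-1-yl acetate | CC(C)=CCC/C(C)=C/COC(C)=O | starting material
6 | (2E)-3-methyl-6-oxohex-2-en-1-yl acetate | O=CCC/C(C)=C/COC(C)=O | intermediate
7 | (4E)-6-acetoxy-4-methylhex-4-enoic acid | OC(=O)CC/C(C)=C/COC(C)=O | intermediate
8 | (4E)-6-acetoxy-4-methylhex-4-enoic tert-butyl carbonic anhydride | CC(C)(C)OC(=O)OC(=O)CC/C(C)=C/COC(C)=O | intermediate
9 | CNP0326957.1, (2E)-3-methyl-6-oxo-6-[(1R,2R)-1,3,3-trimethyl-2-(3-oxobutyl)cyclohexyl]hex-2-en-1-yl acetate | CC(=O)CC[C@@H]1C(C)(C)CCC[C@@]1(C)C(=O)CC/C(C)=C/COC(C)=O | target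

**Step count and risks**

Total steps: 4. Longest linear sequence: 3 (steps 1, 2 and 4).

Most likely to fail, in order:

Step 4. The tertiary radical is flanked by a substituted carbon, so capture by nickel may be slow and elimination may compete. Zerovalent nickel may also ionise the allylic acetate. The facial selectivity at the new quaternary centre is predicted, not proven, and could be modest. The fallback sets out from 3 and from aldehyde 6 (isolated by stopping step 3 after the ozone stage with a Na2SO3 quench) and comes back at 9. Mukaiyama hydration of 3 (Co(acac)2, O2, PhSiH3, i-PrOH) gives the tertiary alcohol 4-[(1R)-2-hydroxy-2,6,6-trimethylcyclohexyl]butan-2-one F1. Acylation with N-phthalimidoyl chlorooxalate (Et3N, DMAP, THF) gives 1,3-dioxoisoindolin-2-yl (2R)-1,3,3-trimethyl-2-(3-oxobutyl)cyclohexyl oxalate F2. F2 and 6 are then joined by radical N-heterocyclic carbene catalysis (N-(2,6-diisopropylphenyl) cycloheptane-fused thiazolium salt 10 mol %, Cs2CO3, DMSO, 60 °C). The Breslow intermediate of 6 reduces F2 by one electron, F2 loses phthalimide and two CO2 to give the same tertiary radical, and radical–radical coupling followed by loss of the carbene gives 9. No nickel is present, so the allylic acetate is not at risk; use of an oxalate in place of the usual carboxylate-derived ester in this catalysis is an extension of known practice.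

Step 2. The tertiary radical may add to the side-chain ketone (5-exo), the cobalt hydride may isomerise the alkene into the tetrasubstituted position (which would erase the ring stereocentre), and the δ-keto tertiary bromide may ionise on handling. The fallback sets out from 3 and comes back at 9, with the ketone masked throughout. Ethylene glycol, PPTS, benzene, reflux gives 2-methyl-2-{2-[(1R)-2,6,6-trimethylcyclohex-2-en-1-yl]ethyl}-1,3-dioxolane F3. The same radical hydrobromination gives 2-{2-[(1R)-2-bromo-2,6,6-trimethylcyclohexyl]ethyl}-2-methyl-1,3-dioxolane F4. Nickel coupling with 7 as in step 4 gives (2E)-3-methyl-6-oxo-6-{(1R,2R)-1,3,3-trimethyl-2-[2-(2-methyl-1,3-dioxolan-2-yl)ethyl]cyclohexyl}hex-2-en-1-yl acetate F5. PPTS in acetone/H2O at 50 °C then releases 9. This costs two more steps but removes the carbonyl from both radical steps.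

Step 3. Ozone may also attack the allylic acetate alkene, and HOCl may chlorinate the remaining alkene if the peroxide scavenging is incomplete. The fallback sets out from 5 and comes back at 6. mCPBA (1.0 equiv, CH2Cl2, 0 °C) epoxidises only the distal alkene to give (2E)-5-(3,3-dimethyloxiran-2-yl)-3-methylpent-2-en-1-yl acetate F6. HIO4·2H2O (THF/H2O, 0 °C) cleaves F6 to 6, which is oxidised to 7 with NaClO2, NaH2PO4 and 2-methylbut-2-ene.

**Further compounds**
F1 | step 4 | 4-[(1R)-2-hydroxy-2,6,6-trimethylcyclohexyl]butan-2-one (both carbinol epimers) | CC(=O)CC[C@H]1C(C)(O)CCCC1(C)C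
F2 | step 4 | 1,3-dioxoisoindolin-2-yl (2R)-1,3,3-trimethyl-2-(3-oxobutyl)cyclohexyl oxalate | CC(=O)CC[C@H]1C(C)(OC(=O)C(=O)ON2C(=O)c3ccccc3C2=O)CCCC1(C)C
F3 | step 2 | 2-methyl-2-{2-[(1R)-2,6,6-trimethylcyclohex-2-en-1-yl]ethyl}-1,3-dioxolane | CC1(CC[C@H]2C(C)=CCCC2(C)C)OCCO1
F4 | step 2 | 2-{2-[(1R)-2-bromo-2,6,6-trimethylcyclohexyl]ethyl}-2-methyl-1,3-dioxolane (both epimers at the C–Br carbon) | CC1(CC[C@H]2C(C)(Br)CCCC2(C)C)OCCO1
F5 | step 2 | (2E)-3-methyl-6-oxo-6-{(1R,2R)-1,3,3-trimethyl-2-[2-(2-methyl-1,3-dioxolan-2-yl)ethyl]cyclohexyl}hex-2-en-1-yl acetate | CC1(CC[C@@H]2C(C)(C)CCC[C@@]2(C)C(=O)CC/C(C)=C/COC(C)=O)OCCO1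
F6 | step 3 | (2E)-5-(3,3-dimethyloxiran-2-yl)-3-methylpent-2-en-1-yl acetate (racemic at the oxirane carbon) | CC1(C)OC1CC/C(C)=C/COC(C)=O
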